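All runs stem from a simulated flask for substances that don't exist; the scatter is artificial.

I start with the easy step, the feed, and then follow rates, as fractions of the charge per minute.

| flask | substrate | gas phase | catalyst | remark | time |
|---|---|---|---|---|---|
| Thursday's | 0.022 M (fed, over 6.0 min) | 0.65 mM (held) | 0.20 mM | run made earlier; the fed solution adds 0.50 times the starting volume |  |
| epsilon | 0.0060 M (fed, over 6.0 min) | 0.65 mM (held) | 0.80 mM | the fed solution adds 0.50 times the starting volume | 6.0 min |
| eta | 0.020 M (fed, over 4.0 min) | 0.65 mM (held) | 0.050 mM | the fed solution adds 0.50 times the starting volume | 6.0 min |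
| alpha | 0.010 M (fed, over 20 min) | 0.65 mM (held) | 0.30 mM | the fed solution adds 0.50 times the starting volume | 6.0 min |
| beta | 0.080 M (fed, over 20 min) | 0.65 mM (held) | 0.20 mM | the fed solution adds 0.50 times the starting volume | 6.0 min |
| delta | 0.040 M (fed, over 25 min) | 0.65 mM (held) | 0.40 mM | the fed solution adds 0.50 times the starting volume | 6.0 min |
| gamma | 0.020 M (fed, over 6.0 min) | 0.65 mM (held) | 0.20 mM | the fed solution adds 0.50 times the starting volume | 6.0 min |

Thursday's run (percent of the substrate charged)

| time / min | target / % | substrate / % |
|---|---|---|
| 0.500 | 6 | 6 |
| 1.00 | 8 | 10 |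
| 1.50 | 10 | 13 |
| 2.00 | 16 | 15 |
| 2.50 | 17 | 19 |
| 3.00 | 25 | 25 |
| 4.00 | 35 | 30 |

(standard deviation of a reading: 2 percentage points)

- charges are per starting volume, the dose included; the dosed solution carries all of it
- at the start none of the gas phase is in solution
- percentages count the whole charge, also what has not yet gone in
- no earlier run changes the charge of catalyst; that part of a forecast is a guess

- the flasks by amount of target, in percent of the substrate charged, highest first, at 6.0 min (epsilon / eta / alpha / beta / delta / gamma)
- the amount of target, in percent of the substrate charged of the flask you put first, at 6.0 min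
- the amount of target, in percent of the substrate charged of the flask you put last, at 6.0 min

1. Thursday's flask takes in 0.167 min⁻¹ of its charge. Target would form at that rate if substrate reacted as it came in.

2. Target forms at 0.0800 min⁻¹ over the first 2.00 min. That is half the feed.

3. Between 2.00 min and 4.00 min it forms at 0.0950 min⁻¹, up by a factor of 1.19. Meanwhile the substrate reading grows to twice its value. So, within the scatter, I read the rate as close to zero order in substrate.

4. I replace the curve by its mean, 0.0875 min⁻¹. Per starting volume, that gives 1.92 mM min⁻¹. I call this the ceiling: the target made per minute while substrate is in stock. The late rate stands 8.57 % above the mean, so my shares may read low by about that.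

5. My rule is to divide the ceiling by the charge, hold it against the feed, and take the lower rate.

6. Beta has Thursday's catalyst. Its ceiling is 0.0241 min⁻¹, and its feed is 0.0500 min⁻¹. So I expect beta at 14.4 %.

7. Epsilon has a ceiling of 0.321 min⁻¹ against a feed of 0.167 min⁻¹. So I expect it first, tracking the feed, with its catalyst a guess.

8. Eta is the flask to watch. It has a quarter of Thursday's catalyst, and no earlier run changes the catalyst. If the ceiling stays, eta reaches 57.8 %. If the ceiling scales with catalyst, eta reaches 14.4 %. I cannot choose between them.

The forecast gives epsilon > gamma > alpha > delta > eta > beta, with 92 % first and 14 % last. It takes the second branch for eta: “I guess the cap scales with catalyst”.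

The flasks give epsilon > gamma > eta > alpha > delta > beta, with 95.3 % first and 15.4 % last.

    gas phase ⇌ dissolved gas, rate k1*(csat - [dissolved gas]) (kL = 0.0570 s⁻¹)
    substrate + dissolved gas + catalyst → catalyst + target (k = 4.60 × 10⁵ M⁻² s⁻¹)
    dissolved gas + target → over-reaction product (k = 0.300 M⁻¹ s⁻¹)

Beta's target of 15.4 % is a mean of 2.05 mM min⁻¹ per starting volume, close to the ceiling of 1.92 mM min⁻¹. Eta was charged with less than Thursday's flask. Even so, eta's target of 54.8 % is a mean of 1.83 mM min⁻¹, also close to the ceiling. Gas uptake is part of what holds beta down: with that resistance taken away, beta goes from 15.4 % to 27.5 %. The hour of the reading counts too: epsilon's target goes from 95.3 % at 6.00 min to 52.6 % at 60.0 min.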